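**Strategy.** Ring B of the target is a C-acylphloroglucinol, i.e. a folded 3,5,7-triketo ester in which the benzophenone carbonyl carbon and the ring B carbon that bears it are C7 and C6 of the chain. That bond is therefore made by Claisen acylation: the methyl carbanion of a 3-prenylated triacetic acid lactone (ring B masked as a 4-hydroxy-2-pyrone, prenyl already on the carbon between two oxygenated carbons) attacks the ester of a silyl-protected methyl 3-hydroxy-2-prenylbenzoate (ring A). In the same flask methoxide opens the pyrone, the chain closes biomimetically by Claisen condensation to the aromatic ring B, and the silyl ether falls off, so the key step ends at the natural product.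

Key step: step 4

Assumption: triacetic acid lactone, methyl 2-bromo-3-hydroxybenzoate, prenyl acetate and prenyl bromide are taken as catalogue chemicals. The target has no stereocentre and no stereogenic double bond, so no step has to control configuration.

**Step 1**
Reactants: 1 triacetic acid lactone (4-hydroxy-6-methyl-2H-pyran-2-one)
Product: 2 4-hydroxy-6-methyl-3-(3-methylbut-2-en-1-yl)-2H-pyran-2-one
Conditions: 1 (1.5 equiv), prenyl acetate, Pd(PPh3)4 (5 mol %), DBU (1.5 equiv), THF, 60 °C
Reagents that add atoms: prenyl acetate (3-methylbut-2-en-1-yl acetate), CC(C)=CCOC(C)=O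
Why: Tsuji–Trost allylation, in which zerovalent palladium ionises prenyl acetate to the 1,1-dimethylallyl palladium complex and the soft pyronate attacks its unsubstituted terminus through C3, the only nucleophilic carbon of 1, while any 4-O-prenyl ether should re-ionise under the catalyst so that the C3-prenyl compound accumulates as the thermodynamic product.

**Step 2**
Reactants: 3 methyl 2-bromo-3-hydroxybenzoate
Product: 4 methyl 2-bromo-3-[(tert-butyldimethylsilyl)oxy]benzoate
Conditions: TBSCl, imidazole, DMF, rt
Reagents that add atoms: TBSCl (tert-butyldimethylsilyl chloride), CC(C)(C)[Si](C)(C)Cl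
Why: Imidazole-promoted silylation of a phenol, which masks the acidic OH for the organozinc and carbanion steps with a group that methoxide should remove in step 4.

**Step 3**
Reactants: 4 methyl 2-bromo-3-[(tert-butyldimethylsilyl)oxy]benzoate
Product: 5 methyl 3-[(tert-butyldimethylsilyl)oxy]-2-(3-methylbut-2-en-1-yl)benzoate
Conditions: Me2C=CHCH2ZnBr (from prenyl bromide, Zn, LiCl, THF), Pd(OAc)2 (2 mol %), CPhos (4 mol %), THF, rt
Reagents that add atoms: prenylzinc bromide, CC(C)=CC[Zn]Br (made from prenyl bromide, CC(C)=CCBr, and zinc dust)
Why: Negishi cross-coupling (oxidative addition of the aryl bromide to zerovalent palladium, transmetalation from the allylic zinc, reductive elimination), in which the bulky biarylphosphine should favour the linear prenyl arene over the reverse-prenyl isomer and the mild room-temperature conditions should spare the ester and the silyl ether.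

**Step 4**
Reactants: 2 4-hydroxy-6-methyl-3-(3-methylbut-2-en-1-yl)-2H-pyran-2-one; 5 methyl 3-[(tert-butyldimethylsilyl)oxy]-2-(3-methylbut-2-en-1-yl)benzoate
Product: 8 cudraphenone D, via phenacylpyrone 6 (not isolated), via triketo ester 7 (not isolated)
Conditions: 2 (2.2 equiv), LiN(iPr)2 (4.4 equiv), THF, −78 to 0 °C; 5 (1.0 equiv), −78 to 0 °C; then MeOH, Mg(OMe)2 (5 equiv), reflux, argon; cold 1 M HCl work-up
Reagents that add atoms: none
Why: LiN(iPr)2 converts 2 into its dianion (4-oxido pyrone with a carbanion on the 6-methyl group), and this carbon, the last deprotonated and most basic site with C3 blocked by the prenyl group, adds to the ester carbonyl of 5 and expels methoxide (Claisen acylation), which creates the ketone C–C bond and gives 6 as its enolate. Methanolic Mg(OMe)2 then opens the lactone at C2 to the magnesium-chelated triketo ester 7, whose C6 carbanion attacks the ester carbon in a 6-exo-trig Claisen (Dieckmann-type) closure; loss of methoxide and enolisation give the aromatic ring B, and methoxide also cleaves the aryl silyl ether to free the ring A phenol. The closest known reactions are the acylation of the triacetic acid lactone dianion with aromatic esters and the biomimetic base-induced conversion of 6-(2-oxoalkyl)-4-hydroxy-2-pyrones and 3,5,7-triketo esters into acylphloroglucinols. No stereocentre is formed in the product, since the enolisable C2 of 7 becomes an aromatic carbon. The selectivity needed is Claisen over aldol folding of 7: the aldol alternative (C2 onto the C7 ketone) would give a ring whose C2 is quaternary (prenyl and CO2Me) and cannot aromatise, and the C7 carbonyl is shielded by the ortho-prenyl group of ring A, so that closure should stay reversible while the Claisen closure is driven by aromatisation. Two equivalents of dianion per ester (the second acting as base for 6) keep free amide base away from the benzylic–allylic CH2 of 5.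

**Compound list**
1 | triacetic acid lactone (4-hydroxy-6-methyl-2H-pyran-2-one) | CC1=CC(O)=CC(=O)O1 | starting material
2 | 4-hydroxy-6-methyl-3-(3-methylbut-2-en-1-yl)-2H-pyran-2-one | CC1=CC(O)=C(CC=C(C)C)C(=O)O1 | intermediate
3 | methyl 2-bromo-3-hydroxybenzoate | COC(=O)c1cccc(O)c1Br | starting material
4 | methyl 2-bromo-3-[(tert-butyldimethylsilyl)oxy]benzoate | COC(=O)c1cccc(O[Si](C)(C)C(C)(C)C)c1Br | intermediate
5 | methyl 3-[(tert-butyldimethylsilyl)oxy]-2-(3-methylbut-2-en-1-yl)benzoate | COC(=O)c1cccc(O[Si](C)(C)C(C)(C)C)c1CC=C(C)C | intermediate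
6 | 6-{2-[3-(tert-butyldimethylsilyloxy)-2-(3-methylbut-2-en-1-yl)phenyl]-2-oxoethyl}-4-hydroxy-3-(3-methylbut-2-en-1-yl)-2H-pyran-2-one (phenacylpyrone) | CC(C)=CCc1c(O[Si](C)(C)C(C)(C)C)cccc1C(=O)CC1=CC(O)=C(CC=C(C)C)C(=O)O1 | intermediate (not isolated)
7 | methyl 7-[3-(tert-butyldimethylsilyloxy)-2-(3-methylbut-2-en-1-yl)phenyl]-2-(3-methylbut-2-en-1-yl)-3,5,7-trioxoheptanoate (triketo ester; racemic at the enolisable C2) | COC(=O)C(CC=C(C)C)C(=O)CC(=O)CC(=O)c1cccc(O[Si](C)(C)C(C)(C)C)c1CC=C(C)C | intermediate (not isolated)
8 | cudraphenone D, [3-hydroxy-2-(3-methylbut-2-en-1-yl)phenyl][2,4,6-trihydroxy-3-(3-methylbut-2-en-1-yl)phenyl]methanone | CC(C)=CCc1c(O)cccc1C(=O)c1c(O)cc(O)c(CC=C(C)C)c1O | target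

**Step count and risk**
Total steps: 4. Longest linear sequence: 3 (3 → 4 → 5 → 8).

Steps most likely to fail, in order of risk:

Step 4. Proton transfer from the doubly activated CH2 of 5 (benzylic, allylic and ortho to the ester) to the pyrone dianion, or slow addition to the ortho-substituted ester carbonyl, may keep the two fragments from being joined. The fallback sets out from 5 and comes back to the route at 6; it moves the electrophile to the aldehyde level, where carbonyl addition should be much faster than proton transfer. Compound 5 is reduced with iBu2AlH (CH2Cl2, −78 °C) to {3-[(tert-butyldimethylsilyl)oxy]-2-(3-methylbut-2-en-1-yl)phenyl}methanol F1, which MnO2 (CH2Cl2, rt) oxidises to 3-[(tert-butyldimethylsilyl)oxy]-2-(3-methylbut-2-en-1-yl)benzaldehyde F2. The dianion of 2 (LiN(iPr)2, THF, −78 °C) adds to F2 in an aldol-type reaction to give racemic 6-{2-[3-(tert-butyldimethylsilyloxy)-2-(3-methylbut-2-en-1-yl)phenyl]-2-hydroxyethyl}-4-hydroxy-3-(3-methylbut-2-en-1-yl)-2H-pyran-2-one F3. Dess–Martin periodinane (CH2Cl2, rt) oxidises the benzylic alcohol of F3 to 6, which is now isolated and then heated with Mg(OMe)2 in MeOH as in the second stage of step 4 to give 8.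

Step 3. Slow oxidative addition or transmetalation at a bromide flanked by the ester and the bulky silyl ether may let coupling through the tertiary carbon of the allylic zinc (reverse-prenyl isomer) or addition of the allylic zinc to the ester compete. The fallback sets out from 4 and comes back at 5; it installs an unsubstituted allyl group, for which no regiochemical question exists, and builds the prenyl terminus afterwards. Stille coupling of 4 with allyltributylstannane (Pd(PPh3)4, toluene, 110 °C) should give methyl 2-allyl-3-[(tert-butyldimethylsilyl)oxy]benzoate F4, and olefin cross-metathesis of F4 with 2-methylbut-2-ene (second-generation Grubbs catalyst, CH2Cl2, 40 °C) should give 5.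

Step 1. Alkylation on the 4-oxygen without equilibration to carbon, a second prenylation at C3, or attack at the tertiary terminus of the allyl palladium complex may erode the C3-monoprenyl product. The fallback sets out from 1 and comes back at 2; it makes the O-allyl ether on purpose and moves the allyl group to C3 by a sigmatropic shift. Compound 1 is O-alkylated with allyl bromide (K2CO3, acetone, reflux) to 4-(allyloxy)-6-methyl-2H-pyran-2-one F5. Claisen rearrangement of F5 (toluene, reflux) should deliver the allyl group to C3 only and give 3-allyl-4-hydroxy-6-methyl-2H-pyran-2-one F6. Cross-metathesis of F6 with 2-methylbut-2-ene (second-generation Grubbs catalyst, CH2Cl2, 40 °C) should give 2.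

**Further compounds**
F1 | step 4 | {3-[(tert-butyldimethylsilyl)oxy]-2-(3-methylbut-2-en-1-yl)phenyl}methanol | CC(C)=CCc1c(O[Si](C)(C)C(C)(C)C)cccc1CO
F2 | step 4 | 3-[(tert-butyldimethylsilyl)oxy]-2-(3-methylbut-2-en-1-yl)benzaldehyde | CC(C)=CCc1c(O[Si](C)(C)C(C)(C)C)cccc1C=O
F3 | step 4 | 6-{2-[3-(tert-butyldimethylsilyloxy)-2-(3-methylbut-2-en-1-yl)phenyl]-2-hydroxyethyl}-4-hydroxy-3-(3-methylbut-2-en-1-yl)-2H-pyran-2-one (racemic) | CC(C)=CCc1c(O[Si](C)(C)C(C)(C)C)cccc1C(O)CC1=CC(O)=C(CC=C(C)C)C(=O)O1
F4 | step 3 | methyl 2-allyl-3-[(tert-butyldimethylsilyl)oxy]benzoate | COC(=O)c1cccc(O[Si](C)(C)C(C)(C)C)c1CC=C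
F5 | step 1 | 4-(allyloxy)-6-methyl-2H-pyran-2-one | CC1=CC(OCC=C)=CC(=O)O1
F6 | step 1 | 3-allyl-4-hydroxy-6-methyl-2H-pyran-2-one | CC1=CC(O)=C(CC=C)C(=O)O1
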